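**Plan**

- Retrosynthetic cuts, in order: the two O-benzyl groups; the flavanone C2–aryl bond (ring C to ring B), giving 7-(benzyloxy)chromone 11 and arylboronic acid 9; the chroman C3–OH/C4–H2 pair, traced back to the C3=C4 alkene of a 2H-chromene; last, the pyran ring D cut twice, at C4–C4a and at O1–C2, giving phenol 1 and the C5 enal 2.
- Enabling feature: ring B is a catechol whose oxygen para to the flavanone carbon (O1 of ring D) has one unsubstituted ortho carbon (C4a), and C2 carries two methyl groups. O1–C8a–C4a–C4–C3–C2 is therefore the skeleton of a 1-oxatriene (o-quinone methide) whose 6π closure is ring D. The C3–OH/C4–H2 pattern is that chromene after epoxidation and hydride opening.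
- Forward order: ring D on the bromophenol (step 1), epoxidation and hydride opening, bromine to boron, union with rings A/C by conjugate addition to the chromone, hydrogenolysis.
- Stereochemistry: chroman C3 (S) comes from the (S,S)-(salen)MnCl epoxidation and is kept in the C4-selective hydride opening. Flavanone C2 (S) comes from the chiral pyridine-oxazoline palladium catalyst; this base-labile centre is made in the last C–C bond-forming step and afterwards sees only neutral hydrogenolysis.

Key step: step 1

Assumption: 2-(benzyloxy)-4-bromophenol, 7-hydroxychromone and (R)-t-BuPyOx are taken as catalogue compounds; the phenol would otherwise follow from 2-(benzyloxy)phenol and NBS (bromination para to the free OH).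

**Route**

Step 1
Reactants: 1 2-(benzyloxy)-4-bromophenol; 2 3-methylbut-2-enal (1.5 equiv); 3 phenylboronic acid (1.0 equiv)
Product: 6 8-(benzyloxy)-6-bromo-2,2-dimethyl-2H-chromene, via benzodioxaborin 4 (not isolated), via o-quinone methide 5 (not isolated)
Conditions: AcOH (cat.), toluene, reflux, Dean–Stark trap
Reagents that add atoms: none
Why: Phenol 1 and 3 form an aryl phenylboronate that binds the aldehyde of 2 and delivers it through a six-membered transition state to the only free ortho carbon, which makes the aryl–C4 bond and the temporary dioxaborin ring of 4; at reflux 4 cycloreverts with loss of the PhB=O unit (as boroxine) to o-quinone methide 5, whose 1-oxatriene closes to the 2H-pyran and so makes the O1–C2 bond. The closest known reaction type is the phenylboronic acid-mediated ortho-specific condensation of phenols with α,β-unsaturated aldehydes to 2H-chromenes, a formal [3+3] annulation. Ring D closes by thermal disrotatory oxa-6π electrocyclization, while the dioxaborin ring before it closes by boron-tethered ortho-hydroxyalkylation and is lost again in the same flask. No stereocentre is formed, since C2 carries two methyl groups and C3=C4 stays planar; the alkene is kept on purpose as the handle for step 2. The step needs ortho-C over O- and para-C selectivity and 1,2- over 1,4-addition to the enal: the boron tether allows only ortho delivery, the other ortho position carries OBn and the para position Br, and the β,β-dimethyl substitution of 2 blocks conjugate addition. Rearomatization of ring B should drive the electrocyclization to completion.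

Step 2
Reactants: 6 8-(benzyloxy)-6-bromo-2,2-dimethyl-2H-chromene
Product: 7 (3S,4S)-8-(benzyloxy)-6-bromo-3,4-epoxy-2,2-dimethylchromane
Conditions: (S,S)-(salen)MnCl [(S,S)-N,N'-bis(3,5-di-tert-butylsalicylidene)cyclohexane-1,2-diaminomanganese chloride, trivalent manganese] (4 mol %), 4-phenylpyridine N-oxide (0.2 equiv), aq. NaOCl (pH 11.3), CH2Cl2, 0 °C
Reagents that add atoms: sodium hypochlorite, [Na+].[O-]Cl
Why: Jacobsen epoxidation: the oxo-manganese salen species (pentavalent manganese) transfers oxygen to one face of the cis-disubstituted, aryl-conjugated C3=C4 alkene, the substrate class for which this catalyst is most selective, and the (S,S) catalyst should give the (3S,4S) epoxide and so set chroman C3, while the benzyl ether and the aryl bromide are inert to buffered hypochlorite at 0 °C.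

Step 3
Reactants: 7 (3S,4S)-8-(benzyloxy)-6-bromo-3,4-epoxy-2,2-dimethylchromane
Product: 8 (3S)-8-(benzyloxy)-6-bromo-2,2-dimethylchroman-3-ol
Conditions: LiAlH4 (1.0 equiv), THF, 0 °C; aq. sodium potassium tartrate
Reagents that add atoms: none
Why: Regioselective hydride opening of an aryl epoxide: hydride attacks the benzylic C4 in an SN2 sense, because C3 is shielded by the adjacent quaternary C2, so the C3–O bond is never broken and the 3S configuration is kept, and the aryl bromide and the benzyl ether should not be reduced at 0 °C.

Step 4
Reactants: 8 (3S)-8-(benzyloxy)-6-bromo-2,2-dimethylchroman-3-ol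
Product: 9 [(3S)-8-(benzyloxy)-3-hydroxy-2,2-dimethylchroman-6-yl]boronic acid
Conditions: n-BuLi (2.2 equiv), THF, −78 °C; B(OiPr)3 (3 equiv), −78 °C to rt; 1 M HCl
Reagents that add atoms: triisopropyl borate, CC(C)OB(OC(C)C)OC(C)C; water, O
Why: Bromine–lithium exchange/borylation: the first equivalent of n-BuLi forms the lithium alkoxide, the second exchanges the aryl bromide faster than any ortho- or benzylic deprotonation at −78 °C, and the aryllithium is trapped by the borate and hydrolysed to the boronic acid without touching C3.

Step 5
Reactants: 10 7-hydroxy-4H-chromen-4-one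
Product: 11 7-(benzyloxy)-4H-chromen-4-one
Conditions: BnBr (1.1 equiv), K2CO3, DMF, rt
Reagents that add atoms: benzyl bromide, BrCc1ccccc1
Why: Williamson etherification of the acidic 7-OH (a vinylogous carboxylic acid) masks the phenol as a group that leaves under the same neutral hydrogenolysis as the other benzyl ether.

Step 6
Reactants: 9 [(3S)-8-(benzyloxy)-3-hydroxy-2,2-dimethylchroman-6-yl]boronic acid (1.5 equiv); 11 7-(benzyloxy)-4H-chromen-4-one
Product: 12 (2S)-7-(benzyloxy)-2-[(3S)-8-(benzyloxy)-3-hydroxy-2,2-dimethylchroman-6-yl]chroman-4-one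
Conditions: Pd(OCOCF3)2 (5 mol %), (R)-t-BuPyOx [(R)-4-tert-butyl-2-(pyridin-2-yl)-4,5-dihydrooxazole] (6 mol %), NH4PF6 (30 mol %), H2O (5 equiv), ClCH2CH2Cl, 60 °C
Reagents that add atoms: none
Why: Palladium-catalysed asymmetric conjugate addition of an arylboronic acid to a chromone: transmetalation to the cationic divalent palladium–pyridine-oxazoline complex, enantio-determining insertion of the chromone C2=C3 bond into the aryl–palladium bond and protonolysis of the palladium enolate by water give the flavanone, with flavanone C2 set by the ligand (the (R) ligand is chosen for 2S, the mirror image of the sense in which the (S) ligand arylates cyclic enones, to be confirmed on 11 with phenylboronic acid) and with the remote chroman C3 and its free hydroxyl as spectators in the aqueous, base-free medium.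

Step 7
Reactants: 12 (2S)-7-(benzyloxy)-2-[(3S)-8-(benzyloxy)-3-hydroxy-2,2-dimethylchroman-6-yl]chroman-4-one
Product: 13 (2S)-2-[(3S)-3,8-dihydroxy-2,2-dimethylchroman-6-yl]-7-hydroxychroman-4-one
Conditions: H2 (1 atm), 10% Pd/C, EtOAc/MeOH, rt
Reagents that add atoms: none
Why: Hydrogenolysis of the two aryl benzyl ethers under neutral conditions releases both phenols without base, so the retro-oxa-Michael epimerization of flavanone C2 cannot start, and the reaction is to be stopped at full debenzylation to spare the aryl ketone and the benzylic C2–O1 bond of ring C.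

**Compound list**

1 | 2-(benzyloxy)-4-bromophenol | Oc1ccc(Br)cc1OCc1ccccc1 | starting material
2 | 3-methylbut-2-enal | CC(C)=CC=O | starting material
3 | phenylboronic acid | OB(O)c1ccccc1 | starting material
4 | 8-(benzyloxy)-6-bromo-4-(2-methylprop-1-en-1-yl)-2-phenyl-4H-1,3,2-benzodioxaborinine (racemic at C4) | CC(C)=CC1OB(c2ccccc2)Oc2c(OCc3ccccc3)cc(Br)cc21 | intermediate
5 | 2-(benzyloxy)-4-bromo-6-(3-methylbut-2-en-1-ylidene)cyclohexa-2,4-dien-1-one | CC(C)=CC=C1C=C(Br)C=C(OCc2ccccc2)C1=O | intermediate
6 | 8-(benzyloxy)-6-bromo-2,2-dimethyl-2H-chromene | CC1(C)C=Cc2cc(Br)cc(OCc3ccccc3)c2O1 | intermediate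
7 | (3S,4S)-8-(benzyloxy)-6-bromo-3,4-epoxy-2,2-dimethylchromane | CC1(C)Oc2c(OCc3ccccc3)cc(Br)cc2[C@@H]3O[C@@H]31 | intermediate
8 | (3S)-8-(benzyloxy)-6-bromo-2,2-dimethylchroman-3-ol | CC1(C)Oc2c(OCc3ccccc3)cc(Br)cc2C[C@@H]1O | intermediate
9 | [(3S)-8-(benzyloxy)-3-hydroxy-2,2-dimethylchroman-6-yl]boronic acid | CC1(C)Oc2c(OCc3ccccc3)cc(B(O)O)cc2C[C@@H]1O | intermediate
10 | 7-hydroxy-4H-chromen-4-one | O=c1ccoc2cc(O)ccc12 | starting material
11 | 7-(benzyloxy)-4H-chromen-4-one | O=c1ccoc2cc(OCc3ccccc3)ccc12 | intermediate
12 | (2S)-7-(benzyloxy)-2-[(3S)-8-(benzyloxy)-3-hydroxy-2,2-dimethylchroman-6-yl]chroman-4-one | CC1(C)Oc2c(OCc3ccccc3)cc([C@@H]3CC(=O)c4ccc(OCc5ccccc5)cc4O3)cc2C[C@@H]1O | intermediate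
13 | (2S)-2-[(3S)-3,8-dihydroxy-2,2-dimethylchroman-6-yl]-7-hydroxychroman-4-one | CC1(C)Oc2c(O)cc([C@@H]3CC(=O)c4ccc(O)cc4O3)cc2C[C@@H]1O | target

**Step count**

Total: 7 steps. Longest linear sequence: 6 steps (1, 2, 3, 4, 6, 7); step 5 is a one-step side branch.

**Steps most likely to fail**

Step 6. The carbopalladation of the electron-rich 7-alkoxychromone may be slow, so that protodeboronation of the electron-rich arylboronic acid wins, or facial control may be insufficient. The fallback sets out from 8 and builds ring C by cyclization instead of arylation. Bromine–lithium exchange (n-BuLi, 2.2 equiv, THF, −78 °C) and a DMF quench would give (3S)-8-(benzyloxy)-3-hydroxy-2,2-dimethylchromane-6-carbaldehyde F1. Claisen–Schmidt condensation of F1 with commercial 1-[4-(benzyloxy)-2-hydroxyphenyl]ethanone (KOH, EtOH) would give (E)-1-[4-(benzyloxy)-2-hydroxyphenyl]-3-[(3S)-8-(benzyloxy)-3-hydroxy-2,2-dimethylchroman-6-yl]prop-2-en-1-one F2. NaOAc in refluxing EtOH would close F2 by oxa-Michael addition to 12 together with its C2 epimer (2R)-7-(benzyloxy)-2-[(3S)-8-(benzyloxy)-3-hydroxy-2,2-dimethylchroman-6-yl]chroman-4-one F3. The two are diastereomers and would be separated by preparative HPLC on a chiral stationary phase; F3 would be recycled through F2 under the same base treatment, which does not touch chroman C3. The fallback comes back at 12.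

Step 1. The ortho-hydroxyalkylation of the bromine-deactivated, ortho-alkoxy phenol may stay incomplete, while the enal self-condenses or the quinone methide dimerizes. The fallback sets out from 1 and makes the two ring bonds in separate events. O-Alkylation with 3-chloro-3-methylbut-1-yne (K2CO3, KI cat., CuI cat., DMF, 60 °C) would give 2-(benzyloxy)-4-bromo-1-[(2-methylbut-3-yn-2-yl)oxy]benzene F4. Heating F4 in N,N-diethylaniline at about 190 °C would trigger the aryl propargyl ether Claisen rearrangement to the free ortho position, followed by 1,5-hydrogen shift and oxa-6π closure. The fallback comes back at 6.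

Step 7. Hydrogenolysis may over-reduce: the benzylic C2–O1 bond of ring C may open, or the aryl ketone may be reduced, before both benzyl ethers are gone. The fallback sets out from 9 and removes the benzyl group before the flavanone exists. Hydrogenolysis of 9 (H2, 10% Pd/C, MeOH) would give [(3S)-3,8-dihydroxy-2,2-dimethylchroman-6-yl]boronic acid F5. F5 would then be added to unprotected 10 under the step 6 catalyst system, whose aqueous, base-free medium should tolerate free phenols. The fallback comes back at 13.

**Further compounds**

F1 | step 6 | (3S)-8-(benzyloxy)-3-hydroxy-2,2-dimethylchromane-6-carbaldehyde | CC1(C)Oc2c(OCc3ccccc3)cc(C=O)cc2C[C@@H]1O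
F2 | step 6 | (E)-1-[4-(benzyloxy)-2-hydroxyphenyl]-3-[(3S)-8-(benzyloxy)-3-hydroxy-2,2-dimethylchroman-6-yl]prop-2-en-1-one | CC1(C)Oc2c(OCc3ccccc3)cc(/C=C/C(=O)c3ccc(OCc4ccccc4)cc3O)cc2C[C@@H]1O
F3 | step 6 | (2R)-7-(benzyloxy)-2-[(3S)-8-(benzyloxy)-3-hydroxy-2,2-dimethylchroman-6-yl]chroman-4-one | CC1(C)Oc2c(OCc3ccccc3)cc([C@H]3CC(=O)c4ccc(OCc5ccccc5)cc4O3)cc2C[C@@H]1O
F4 | step 1 | 2-(benzyloxy)-4-bromo-1-[(2-methylbut-3-yn-2-yl)oxy]benzene | C#CC(C)(C)Oc1ccc(Br)cc1OCc1ccccc1
F5 | step 7 | [(3S)-3,8-dihydroxy-2,2-dimethylchroman-6-yl]boronic acid | CC1(C)Oc2c(O)cc(B(O)O)cc2C[C@@H]1O
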